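**Assumption:** the target has no stereocentre and no stereogenic double bond, so it is achiral and the compound as drawn is the only stereoisomer; compound 1 is taken as a catalogue building block.

## Retrosynthetic overview

1. 8 ⇐ 7: chelation-controlled cleavage of the 5-O-methyl ether only.
2. 7 ⇐ 4: new C2'–O bond by para-oxygenation of the ring B phenol; the quinone so formed is the internal oxidant that dehydrogenates C2–C3.
3. 4 ⇐ 1 + 2: aldol condensation, then O1–C2 bond by oxa-Michael closure.
4. Ring order: rings A and B are bought; ring C is closed in step 1 and aromatised to the pyranone in step 2.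

## Route

Step 1
Reactants: 1 1-(2-hydroxy-3,4,5,6-tetramethoxyphenyl)ethan-1-one; 2 3-hydroxy-4-methoxybenzaldehyde (isovanillin)
Product: 4 rac-2-(3-hydroxy-4-methoxyphenyl)-5,6,7,8-tetramethoxychroman-4-one, via chalcone 3 (not isolated)
Conditions: KOH (6 equiv), EtOH/H2O, rt, 36 h; then AcOH to pH 6, reflux, 12 h
Reagents that add atoms: none
Why: Claisen–Schmidt aldol condensation (the phenoxide of 2 is meta to the aldehyde and does not deactivate it) followed by acetate-buffered 6-endo oxa-Michael closure, which is favoured for 6'-methoxy-2'-hydroxychalcones; the C2 stereocentre forms racemic and is erased in step 2.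

Step 2
Reactants: 4 rac-2-(3-hydroxy-4-methoxyphenyl)-5,6,7,8-tetramethoxychroman-4-one
Product: 7 2-(2,5-dihydroxy-4-methoxyphenyl)-5,6,7,8-tetramethoxy-4H-chromen-4-one, via quinonyl flavanone 5 (not isolated), via quinone methide 6 (not isolated)
Conditions: (KSO3)2NO (2.2 equiv), KH2PO4 buffer (pH 6), acetone/H2O, 0 °C to rt; extract into CH2Cl2; then Et3N (0.3 equiv), CH2Cl2, Ar, rt; 1 M HCl wash
Reagents that add atoms: potassium nitrosodisulfonate (Fremy's salt), [K+].[K+].[O]N(S(=O)(=O)[O-])S(=O)(=O)[O-]
Why: Proposed new method: an oxygenative redox-relay aromatisation in which the nitroxide oxidises the only free phenol at its open para position (Teuber oxidation; ring A has no free OH and is inert) to give quinone 5 with the new C2'–O bond; Et3N then removes the C2–H, which is vinylogous to the quinone carbonyl, to give the ortho-quinone methide 6, and a [1,5]-hydrogen shift (or deprotonation) of the C3–H, now alpha to the ketone and vinylogous to C2'=O, re-aromatises ring B and leaves the C2=C3 double bond, so the two oxidising equivalents stored in the quinone are spent inside the molecule and the ring size is already fixed; quinone/hydroquinone exchange between molecules is reversible and funnels into 7 because only 5 can tautomerise; closest known reaction types are the Teuber phenol-to-para-quinone oxidation, the base-catalysed alkylquinone to quinone methide tautomerism (ubiquinone to ubichromenol, 1-hydroxyalkylquinone to acylhydroquinone) and the quinone (DDQ) dehydrogenation of flavanones.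

Step 3
Reactants: 7 2-(2,5-dihydroxy-4-methoxyphenyl)-5,6,7,8-tetramethoxy-4H-chromen-4-one
Product: 8 2-(2,5-dihydroxy-4-methoxyphenyl)-5-hydroxy-6,7,8-trimethoxy-4H-chromen-4-one
Conditions: BCl3 (4 equiv), CH2Cl2, −40 to 0 °C; then aq. HCl/MeOH
Reagents that add atoms: none
Why: Chelation-controlled Lewis acid ether cleavage: BCl3 bound to the C4 carbonyl activates only the peri 5-OMe (six-membered chelate) for chloride attack, as in the selective 5-O-demethylation of polymethoxyflavones, while the two phenols are merely masked as aryloxyboranes and freed on work-up.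

## Compound list

1 | 1-(2-hydroxy-3,4,5,6-tetramethoxyphenyl)ethan-1-one (2'-hydroxy-3',4',5',6'-tetramethoxyacetophenone) | CC(=O)c1c(O)c(OC)c(OC)c(OC)c1OC | starting material
2 | 3-hydroxy-4-methoxybenzaldehyde (isovanillin) | COc1ccc(C=O)cc1O | starting material
3 | (E)-1-(2-hydroxy-3,4,5,6-tetramethoxyphenyl)-3-(3-hydroxy-4-methoxyphenyl)prop-2-en-1-one | COc1ccc(/C=C/C(=O)c2c(O)c(OC)c(OC)c(OC)c2OC)cc1O | intermediate (not isolated)
4 | rac-2-(3-hydroxy-4-methoxyphenyl)-5,6,7,8-tetramethoxychroman-4-one (racemic at C2) | COc1ccc(C2CC(=O)c3c(OC)c(OC)c(OC)c(OC)c3O2)cc1O | intermediate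
5 | rac-2-(4-methoxy-3,6-dioxocyclohexa-1,4-dien-1-yl)-5,6,7,8-tetramethoxychroman-4-one (racemic at C2) | COC1=CC(=O)C(C2CC(=O)c3c(OC)c(OC)c(OC)c(OC)c3O2)=CC1=O | intermediate (not isolated)
6 | (E)-2-(3-hydroxy-4-methoxy-6-oxocyclohexa-2,4-dien-1-ylidene)-5,6,7,8-tetramethoxychroman-4-one | O=C1C/C(=C2\C(=O)C=C(OC)C(O)=C2)Oc2c(OC)c(OC)c(OC)c(OC)c12 | intermediate (not isolated)
7 | 2-(2,5-dihydroxy-4-methoxyphenyl)-5,6,7,8-tetramethoxy-4H-chromen-4-one | COc1cc(O)c(-c2cc(=O)c3c(OC)c(OC)c(OC)c(OC)c3o2)cc1O | intermediate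
8 | 2-(2,5-dihydroxy-4-methoxyphenyl)-5-hydroxy-6,7,8-trimethoxy-4H-chromen-4-one (achiral) | COc1cc(O)c(-c2cc(=O)c3c(O)c(OC)c(OC)c(OC)c3o2)cc1O | target

## Step count and risks

Total steps: 3. Longest linear sequence: 3.

With three steps in all, each is ranked here, most risky first.

Step 2 (the new cascade) is the main risk. The quinone 5 may tautomerise already in the buffer and be over-oxidised, the flavanone may ring-open under the amine, or the tautomerisation may stall. The fallback uses known chemistry only, sets out from 4 and comes back at 7. Compound 4 is dehydrogenated with I2 (10 mol%) in DMSO at 120 °C to the flavone 2-(3-hydroxy-4-methoxyphenyl)-5,6,7,8-tetramethoxy-4H-chromen-4-one F3. Teuber oxidation of F3 with (KSO3)2NO in KH2PO4-buffered acetone/H2O gives the flavone quinone 2-(4-methoxy-3,6-dioxocyclohexa-1,4-dien-1-yl)-5,6,7,8-tetramethoxy-4H-chromen-4-one F4. Aqueous Na2S2O4 reduces F4 to 7. This costs two extra steps.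

Step 3 is the second risk. The aryloxyborane at O5' could deliver boron to the neighbouring 4'-OMe, a second cleavage could occur at 6-OMe, and the free hydroquinone may oxidise on work-up. The fallback sets out from 7 and comes back at 8, masking the hydroquinone first. Ac2O/pyridine gives the diacetate 2-[2,5-bis(acetyloxy)-4-methoxyphenyl]-5,6,7,8-tetramethoxy-4H-chromen-4-one F5. BCl3 in CH2Cl2 at −40 to 0 °C then cleaves only the 5-OMe to give 2-[2,5-bis(acetyloxy)-4-methoxyphenyl]-5-hydroxy-6,7,8-trimethoxy-4H-chromen-4-one F6; the acetoxy groups cannot chelate boron to the 4'-OMe and make ring B electron-poor. HCl in MeOH at 40 °C removes both acetates to give 8.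

Step 1 is the third risk. The unprotected aldehyde may condense sluggishly as its phenoxide, and the chalcone–flavanone equilibrium may stay incomplete in the one-pot. The fallback sets out from 1 and comes back at 4, separating condensation, ring closure and unmasking. Compound 1 and commercial 3-(benzyloxy)-4-methoxybenzaldehyde (KOH, EtOH, rt) give the crystalline chalcone (E)-3-[3-(benzyloxy)-4-methoxyphenyl]-1-(2-hydroxy-3,4,5,6-tetramethoxyphenyl)prop-2-en-1-one F1. NaOAc in refluxing EtOH closes it to rac-2-[3-(benzyloxy)-4-methoxyphenyl]-5,6,7,8-tetramethoxychroman-4-one F2. Hydrogenolysis (H2, 10 wt% Pd on carbon, EtOAc, rt) then gives 4.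

## Further compounds

F1 | step 1 | (E)-3-[3-(benzyloxy)-4-methoxyphenyl]-1-(2-hydroxy-3,4,5,6-tetramethoxyphenyl)prop-2-en-1-one | COc1ccc(/C=C/C(=O)c2c(O)c(OC)c(OC)c(OC)c2OC)cc1OCc1ccccc1
F2 | step 1 | rac-2-[3-(benzyloxy)-4-methoxyphenyl]-5,6,7,8-tetramethoxychroman-4-one | COc1ccc(C2CC(=O)c3c(OC)c(OC)c(OC)c(OC)c3O2)cc1OCc1ccccc1
F3 | step 2 | 2-(3-hydroxy-4-methoxyphenyl)-5,6,7,8-tetramethoxy-4H-chromen-4-one | COc1ccc(-c2cc(=O)c3c(OC)c(OC)c(OC)c(OC)c3o2)cc1O
F4 | step 2 | 2-(4-methoxy-3,6-dioxocyclohexa-1,4-dien-1-yl)-5,6,7,8-tetramethoxy-4H-chromen-4-one | COC1=CC(=O)C(c2cc(=O)c3c(OC)c(OC)c(OC)c(OC)c3o2)=CC1=O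
F5 | step 3 | 2-[2,5-bis(acetyloxy)-4-methoxyphenyl]-5,6,7,8-tetramethoxy-4H-chromen-4-one | COc1cc(OC(C)=O)c(-c2cc(=O)c3c(OC)c(OC)c(OC)c(OC)c3o2)cc1OC(C)=O
F6 | step 3 | 2-[2,5-bis(acetyloxy)-4-methoxyphenyl]-5-hydroxy-6,7,8-trimethoxy-4H-chromen-4-one | COc1cc(OC(C)=O)c(-c2cc(=O)c3c(O)c(OC)c(OC)c(OC)c3o2)cc1OC(C)=O
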